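Retrosynthetic cuts, in order: the C1 ester and oxidation level; C2'–C3' (sp3–sp2 coupling); C1'–C2' (olefination); O–C6 of the 1,2-dioxane; O–C3; C2–C3 (aldol).
Enabling feature: in the 1,2-dioxane (O1, O2, C3, C4, C5, C6) the quaternary peroxy carbon C6 (methyl plus side chain) lies 1,4 to the CH carbon C3. An OOH on C3 therefore reaches C6 of a C6–C7 epoxide through a six-membered transition state.
Forward: geraniol supplies C3–C8 as an epoxy aldehyde and an aldol adds C1–C2. A capped hydroperoxide is then placed on C3, acid closes the dioxane (the only ring made), and the released glycol is trimmed to a C6 vinyl group.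
The cyclohexenone ring comes ready-made from dihydro-β-ionone. It is extended to an E-iodoalkene, oxidised to the enone and joined by hydroboration/Suzuki–Miyaura coupling; C1 is raised to the methyl ester last.
Stereochemistry: C6 from the Sharpless epoxide by inversion; C2 from the (S)-oxazolidinone; C3 from the syn-aldol carbinol by SN2 inversion; E-C3'=C4' from syn-carboalumination.
Key step: step 11

Remark: skeleton numbering is used throughout (C1 carboxyl carbon, C2, ring carbons C3–C6, C7/C8 the epoxide CH and its CH2O with C7 ending as C1', C1'–C6' the side chain); TBS = tert-butyldimethylsilyl, TBDPS = tert-butyldiphenylsilyl; dihydro-β-ionone is taken as a commercial flavour chemical (otherwise one conjugate reduction from β-ionone).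

Step 1
Reactants: 1 geraniol
Product: 2 (2R,3R)-2,3-epoxygeraniol
Conditions: Ti(OiPr)4 (5 mol %), D-(−)-diethyl tartrate (7 mol %), tBuOOH, 4 Å MS, CH2Cl2, −20 °C
Reagents that add atoms: tert-butyl hydroperoxide CC(C)(C)OO
Why: Sharpless asymmetric epoxidation touches only the allylic alkene, and the titanium/D-(−)-tartrate complex delivers oxygen to the face that gives the (2R,3R)-epoxide, which fixes the future C6 and C7.

Step 2
Reactants: 2 (2R,3R)-2,3-epoxygeraniol
Product: 3 (2R,3R)-2,3-epoxygeranyl TBS ether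
Conditions: TBSCl, imidazole, DMF, 0 °C → rt
Reagents that add atoms: tert-butyldimethylsilyl chloride CC(C)(C)[Si](C)(C)Cl
Why: Imidazole-promoted silyl ether formation caps the only hydroxyl, so that neither Payne rearrangement nor competing nucleophilic attack can occur later.

Step 3
Reactants: 3 (2R,3R)-2,3-epoxygeranyl TBS ether
Product: 5 3-[(2R,3R)-3-(TBSO-methyl)-2-methyloxiran-2-yl]propanal, via secondary ozonide 4 (not isolated)
Conditions: O3, CH2Cl2, −78 °C; then Me2S, −78 °C → rt
Reagents that add atoms: ozone [O-][O+]=O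
Why: Criegee ozonolysis with reductive work-up cleaves the single remaining alkene, while epoxide and silyl ether are inert to ozone and dimethyl sulfide.

Step 4
Reactants: 5 3-[(2R,3R)-3-(TBSO-methyl)-2-methyloxiran-2-yl]propanal; 6 (S)-4-benzyl-3-propanoyl-1,3-oxazolidin-2-one
Product: 9 (4S)-4-benzyl-3-[(2S,3R,6R,7R)-8-(TBSO)-6,7-epoxy-3-hydroxy-2,6-dimethyloctanoyl]-1,3-oxazolidin-2-one, via Z-boron enolate 7 (not isolated), via boron aldolate 8 (not isolated)
Conditions: 6, Bu2BOTf, Et3N, CH2Cl2, 0 °C; 5, −78 → 0 °C; pH 7 buffer, MeOH, 30% H2O2, 0 °C (purify on Et3N-washed SiO2)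
Reagents that add atoms: none
Why: In the Evans syn-aldol reaction the Z-boron enolate reacts through a closed Zimmerman–Traxler chair whose face is dictated by the benzyl group of the auxiliary, which sets (2S,3R) regardless of the remote epoxide, and the cold, buffered protocol keeps the new hydroxyl from opening the epoxide.

Step 5
Reactants: 9 Evans syn-aldol adduct
Product: 10 (2R,3R,6R,7R)-8-(TBSO)-6,7-epoxy-2,6-dimethyloctane-1,3-diol
Conditions: LiBH4, MeOH (1 equiv), Et2O/THF, 0 °C
Reagents that add atoms: none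
Why: Reductive cleavage of the N-acyl oxazolidinone by LiBH4 occurs at the exocyclic carbonyl and, being cold and basic, leaves the epoxide, silyl ether and both new stereocentres unchanged (the C2 descriptor changes only through priority).

Step 6
Reactants: 10 (2R,3R,6R,7R)-8-(TBSO)-6,7-epoxy-2,6-dimethyloctane-1,3-diol
Product: 11 (2R,3R,6R,7R)-1-(TBDPSO)-8-(TBSO)-6,7-epoxy-2,6-dimethyloctan-3-ol
Conditions: TBDPSCl (1.05 equiv), imidazole, CH2Cl2, 0 °C
Reagents that add atoms: tert-butyldiphenylsilyl chloride CC(C)(C)[Si](Cl)(c1ccccc1)c1ccccc1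
Why: Selective silylation works because the bulky chloride distinguishes primary from secondary hydroxyl, and TBDPS is chosen since it outlasts the acidic steps that later remove the peroxyketal and the TBS group.

Step 7
Reactants: 11 (2R,3R,6R,7R)-1-(TBDPSO)-8-(TBSO)-6,7-epoxy-2,6-dimethyloctan-3-ol
Product: 12 (2R,3R,6R,7R)-1-(TBDPSO)-8-(TBSO)-6,7-epoxy-2,6-dimethyloctan-3-yl methanesulfonate
Conditions: MsCl, Et3N, CH2Cl2, −10 °C
Reagents that add atoms: methanesulfonyl chloride CS(=O)(=O)Cl
Why: Mesylation takes place at oxygen with retention at C3 under basic conditions and removes the last free hydroxyl that could attack the epoxide in a 5-exo fashion.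

Step 8
Reactants: 13 2,3-dimethylbut-2-ene
Product: 14 2-methoxyprop-2-yl hydroperoxide
Conditions: O3, MeOH/CH2Cl2, −78 °C
Reagents that add atoms: ozone [O-][O+]=O; methanol CO
Why: Ozonolysis in a participating solvent follows the Criegee mechanism, and methanol traps the carbonyl oxide from the symmetrical alkene to give a hydroperoxide that is capped at one end as an acid-labile ketal.

Step 9
Reactants: 12 C3 mesylate; 14 2-methoxyprop-2-yl hydroperoxide
Product: 15 (2R,3S,6R,7R)-1-(TBDPSO)-8-(TBSO)-6,7-epoxy-3-[(2-methoxypropan-2-yl)peroxy]-2,6-dimethyloctane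
Conditions: 14 (3 equiv), CsOH·H2O (2.5 equiv), DMF, 0 °C → rt
Reagents that add atoms: none
Why: In this SN2 alkylation of a hydroperoxide anion the weakly basic, alpha-effect caesium peroxide displaces the secondary mesylate with inversion and so turns (3R) into the required (3S), while the ketal cap prevents double alkylation and the basic medium leaves the epoxide closed.

Step 10
Reactants: 15 C3 peroxyketal
Product: 16 (2R,3S,6R,7R)-1-(TBDPSO)-8-(TBSO)-6,7-epoxy-3-hydroperoxy-2,6-dimethyloctane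
Conditions: AcOH/THF/H2O, 0 °C → rt, short contact
Reagents that add atoms: none
Why: Mild acid hydrolysis of the acyclic peroxyketal is much faster than cleavage of the silyl ethers and does not touch the C3–O bond, and any ring closure that begins here only gives the product of the next step.

Step 11
Reactants: 16 (2R,3S,6R,7R)-1-(TBDPSO)-8-(TBSO)-6,7-epoxy-3-hydroperoxy-2,6-dimethyloctane
Product: 17 (3S,6S)-3-[(2R)-1-(TBDPSO)propan-2-yl]-6-[(1R)-2-(TBSO)-1-hydroxyethyl]-6-methyl-1,2-dioxane
Conditions: camphor-10-sulfonic acid (10 mol %), CH2Cl2, 0 °C → rt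
Reagents that add atoms: none
Why: The sulfonic acid protonates the epoxide oxygen, the C6–O bond lengthens, and the terminal oxygen of the C3 hydroperoxide attacks C6 anti to the departing oxygen, which forms O–C6 and frees the C7 hydroxyl. The closest known reaction type is the acid-catalysed cyclisation of epoxy hydroperoxides to cyclic peroxides, backed by the perhydrolysis of trisubstituted epoxides at their tertiary carbon. The one ring formed, the 1,2-dioxane, closes in the 6-exo-tet mode. C6 is the only new stereocentre and is fixed by stereospecific inversion of the Sharpless epoxide carbon, independent of ring conformation and of C3, while C2, C3 and C7 are not touched. The step needs attack at C6 and not C7 and attack by the hydroperoxide alone: C6 is tertiary and bears the developing positive charge, C7 would require a 7-endo closure next to the electron-withdrawing CH2OSi group, and since every hydroxyl is silylated no 5-exo tetrahydrofuran closure can intervene. A catalytic Brønsted acid in a non-nucleophilic solvent at low temperature keeps the opening SN2-like and holds back Meinwald rearrangement and acid-induced decay of the secondary hydroperoxide.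

Step 12
Reactants: 17 silylated dioxane
Product: 18 (3S,6S)-3-[(2R)-1-(TBDPSO)propan-2-yl]-6-[(1R)-1,2-dihydroxyethyl]-6-methyl-1,2-dioxane
Conditions: camphor-10-sulfonic acid (cat.), MeOH/CH2Cl2, 0 °C
Reagents that add atoms: none
Why: Acid-catalysed methanolysis (desilylation) removes the primary TBS ether well before the far more acid-stable TBDPS ether, and the dialkyl peroxide tolerates dilute acid.

Step 13
Reactants: 18 dioxane diol
Product: 19 (3S,6S)-6-formyl-6-methyl-3-[(2R)-1-(TBDPSO)propan-2-yl]-1,2-dioxane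
Conditions: NaIO4, THF/pH 7 buffer, 0 °C → rt
Reagents that add atoms: none
Why: Malaprade glycol cleavage is neutral and leaves peroxides alone, and it excises C8 to give the non-enolisable aldehyde whose carbon becomes C1'.

Step 14
Reactants: 19 C6 aldehyde
Product: 20 (3S,6S)-6-ethenyl-6-methyl-3-[(2R)-1-(TBDPSO)propan-2-yl]-1,2-dioxane
Conditions: Ph3PCH3Br, KN(SiMe3)2, THF, 0 °C; then 19, −78 → 0 °C
Reagents that add atoms: methyltriphenylphosphonium bromide C[P+](c1ccccc1)(c1ccccc1)c1ccccc1.[Br-]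
Why: Wittig methylenation by the non-stabilised ylide is fast at low temperature on a non-enolisable aldehyde, and with C1 still a silyl ether no acidified C–H flanks the peroxide, so Kornblum–DeLaMare cleavage is not expected.

Step 15
Reactants: 21 dihydro-β-ionone
Product: 23 2-(but-3-yn-1-yl)-1,3,3-trimethylcyclohex-1-ene, via enol phosphate 22 (not isolated)
Conditions: LiN(iPr)2, THF, −78 °C; ClP(O)(OEt)2, −78 °C → rt; LiN(iPr)2 (2.3 equiv), −78 °C → rt; H2O
Reagents that add atoms: none
Why: Kinetic deprotonation at the methyl group, O-phosphorylation and base-induced elimination of the enol phosphate is the standard conversion of a methyl ketone into a terminal alkyne.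

Step 16
Reactants: 23 2-(but-3-yn-1-yl)-1,3,3-trimethylcyclohex-1-ene
Product: 25 2-[(3E)-4-iodo-3-methylbut-3-en-1-yl]-1,3,3-trimethylcyclohex-1-ene, via alkenylalane 24 (not isolated)
Conditions: Me3Al, Cp2ZrCl2 (25 mol %), CH2Cl2, 0 °C → rt; then I2, THF, −30 → 0 °C
Reagents that add atoms: trimethylaluminium C[Al](C)C; iodine II
Why: Negishi zirconium-catalysed carboalumination adds methyl and aluminium syn across the terminal alkyne with aluminium at the terminus, and iodinolysis with retention gives the E-iodoalkene that carries the C3'=C4' geometry, the tetrasubstituted ring alkene being inert.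

Step 17
Reactants: 25 2-[(3E)-4-iodo-3-methylbut-3-en-1-yl]-1,3,3-trimethylcyclohex-1-ene
Product: 26 3-[(3E)-4-iodo-3-methylbut-3-en-1-yl]-2,4,4-trimethylcyclohex-2-en-1-one
Conditions: CrO3, 3,5-dimethylpyrazole, CH2Cl2, −20 °C
Reagents that add atoms: chromium trioxide O=[Cr](=O)=O
Why: Allylic oxidation by the electrophilic CrO3–dimethylpyrazole complex engages the most electron-rich alkene, and among its allylic sites the ring methylene is favoured because the side-chain methylene is screened by the gem-dimethyl group and could not give a planar enone, while the iodoalkene is inductively deactivated.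

Step 18
Reactants: 20 C6 vinyl dioxane; 26 iodoalkenyl cyclohexenone
Product: 28 (3S,6R)-3-[(2R)-1-(TBDPSO)propan-2-yl]-6-methyl-6-[(3E)-4-methyl-6-(2,6,6-trimethyl-3-oxocyclohex-1-en-1-yl)hex-3-en-1-yl]-1,2-dioxane, via B-alkyl-9-BBN adduct 27 (not isolated)
Conditions: 20, 9-BBN, THF, 0 °C → rt; then H2O, Cs2CO3, 26, Pd(dppf)Cl2 (5 mol %), AsPh3, DMF, rt
Reagents that add atoms: none
Why: Hydroboration places boron on the terminal vinyl carbon for steric reasons, excess borane is destroyed by water before the ketone arrives, and B-alkyl Suzuki–Miyaura coupling with the alkenyl iodide keeps the E geometry at room temperature, a regime in which dialkyl peroxides are known to survive both hydroboration and palladium-catalysed cross-coupling.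

Step 19
Reactants: 28 coupled TBDPS ether
Product: 29 (2R)-2-[(3S,6R)-6-methyl-6-[(3E)-4-methyl-6-(2,6,6-trimethyl-3-oxocyclohex-1-en-1-yl)hex-3-en-1-yl]-1,2-dioxan-3-yl]propan-1-ol
Conditions: HF·pyridine, pyridine/THF, 0 °C → rt
Reagents that add atoms: none
Why: Fluoride desilylation in a buffered, weakly acidic medium frees the primary alcohol without exposing C3–H next to the peroxide to base.

Step 20
Reactants: 29 primary alcohol
Product: 31 (2S)-2-[(3S,6R)-6-methyl-6-[(3E)-4-methyl-6-(2,6,6-trimethyl-3-oxocyclohex-1-en-1-yl)hex-3-en-1-yl]-1,2-dioxan-3-yl]propanoic acid, via C1 aldehyde 30 (not isolated)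
Conditions: TEMPO (20 mol %), PhI(OAc)2 (2.5 equiv), MeCN/pH 7 buffer, rt
Reagents that add atoms: water O
Why: The oxoammonium (TEMPO/PhI(OAc)2) oxidation carries the primary alcohol through the aldehyde hydrate to the acid in a nearly neutral medium, which spares alkene, enone and peroxide and leaves the aldehyde no time for epimerisation at C2 or beta-elimination of the peroxide.

Step 21
Reactants: 31 carboxylic acid
Product: 32 methyl (2S)-2-[(3S,6R)-6-methyl-6-[(3E)-4-methyl-6-(2,6,6-trimethyl-3-oxocyclohex-1-en-1-yl)hex-3-en-1-yl]-1,2-dioxan-3-yl]propanoate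
Conditions: TMSCHN2, toluene/MeOH, 0 °C
Reagents that add atoms: (trimethylsilyl)diazomethane C[Si](C)(C)C=[N+]=[N-]
Why: Diazoalkane esterification proceeds by proton transfer and alkylation without any base, so C2 is not epimerised and the beta-peroxy ester is not opened by E1cB elimination.

Compound list
1 | geraniol, (2E)-3,7-dimethylocta-2,6-dien-1-ol | CC(C)=CCC/C(C)=C/CO | starting material
2 | (2R,3R)-2,3-epoxygeraniol, [(2R,3R)-3-methyl-3-(4-methylpent-3-en-1-yl)oxiran-2-yl]methanol | CC(C)=CCC[C@@]1(C)O[C@@H]1CO | intermediate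
3 | (2R,3R)-2,3-epoxygeranyl TBS ether | CC(C)=CCC[C@@]1(C)O[C@@H]1CO[Si](C)(C)C(C)(C)C | intermediate
4 | secondary ozonide of 3 (3,3-dimethyl-1,2,4-trioxolane bearing the epoxy side chain at C5, not isolated) | CC1(C)OOC(CC[C@@]2(C)O[C@@H]2CO[Si](C)(C)C(C)(C)C)O1 | intermediate
5 | 3-[(2R,3R)-3-(TBSO-methyl)-2-methyloxiran-2-yl]propanal | O=CCC[C@@]1(C)O[C@@H]1CO[Si](C)(C)C(C)(C)C | intermediate
6 | (S)-4-benzyl-3-propanoyl-1,3-oxazolidin-2-one | CCC(=O)N1[C@@H](Cc2ccccc2)COC1=O | starting material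
7 | (Z)-dibutylboron enolate of 6 (not isolated) | C/C=C(\OB(CCCC)CCCC)N1[C@@H](Cc2ccccc2)COC1=O | intermediate
8 | dibutylboron aldolate of 9 (not isolated) | O=C([C@@H](C)[C@H](OB(CCCC)CCCC)CC[C@@]1(C)O[C@@H]1CO[Si](C)(C)C(C)(C)C)N1[C@@H](Cc2ccccc2)COC1=O | intermediate
9 | (4S)-4-benzyl-3-[(2S,3R,6R,7R)-8-(TBSO)-6,7-epoxy-3-hydroxy-2,6-dimethyloctanoyl]-1,3-oxazolidin-2-one | O=C([C@@H](C)[C@H](O)CC[C@@]1(C)O[C@@H]1CO[Si](C)(C)C(C)(C)C)N1[C@@H](Cc2ccccc2)COC1=O | intermediate
10 | (2R,3R,6R,7R)-8-(TBSO)-6,7-epoxy-2,6-dimethyloctane-1,3-diol | OC[C@@H](C)[C@H](O)CC[C@@]1(C)O[C@@H]1CO[Si](C)(C)C(C)(C)C | intermediate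
11 | (2R,3R,6R,7R)-1-(TBDPSO)-8-(TBSO)-6,7-epoxy-2,6-dimethyloctan-3-ol | CC(C)(C)[Si](OC[C@@H](C)[C@H](O)CC[C@@]1(C)O[C@@H]1CO[Si](C)(C)C(C)(C)C)(c1ccccc1)c1ccccc1 | intermediate
12 | (2R,3R,6R,7R)-1-(TBDPSO)-8-(TBSO)-6,7-epoxy-2,6-dimethyloctan-3-yl methanesulfonate | CC(C)(C)[Si](OC[C@@H](C)[C@H](OS(C)(=O)=O)CC[C@@]1(C)O[C@@H]1CO[Si](C)(C)C(C)(C)C)(c1ccccc1)c1ccccc1 | intermediate
13 | 2,3-dimethylbut-2-ene | CC(C)=C(C)C | starting material
14 | 2-methoxyprop-2-yl hydroperoxide | COC(C)(C)OO | intermediate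
15 | (2R,3S,6R,7R)-1-(TBDPSO)-8-(TBSO)-6,7-epoxy-3-[(2-methoxypropan-2-yl)peroxy]-2,6-dimethyloctane | CC(C)(C)[Si](OC[C@@H](C)[C@@H](OOC(C)(C)OC)CC[C@@]1(C)O[C@@H]1CO[Si](C)(C)C(C)(C)C)(c1ccccc1)c1ccccc1 | intermediate
16 | (2R,3S,6R,7R)-1-(TBDPSO)-8-(TBSO)-6,7-epoxy-3-hydroperoxy-2,6-dimethyloctane (key-step precursor) | CC(C)(C)[Si](OC[C@@H](C)[C@@H](OO)CC[C@@]1(C)O[C@@H]1CO[Si](C)(C)C(C)(C)C)(c1ccccc1)c1ccccc1 | intermediate
17 | (3S,6S)-3-[(2R)-1-(TBDPSO)propan-2-yl]-6-[(1R)-2-(TBSO)-1-hydroxyethyl]-6-methyl-1,2-dioxane (key-step product) | CC(C)(C)[Si](OC[C@@H](C)[C@@H]1CC[C@@](C)([C@H](O)CO[Si](C)(C)C(C)(C)C)OO1)(c1ccccc1)c1ccccc1 | intermediate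
18 | (3S,6S)-3-[(2R)-1-(TBDPSO)propan-2-yl]-6-[(1R)-1,2-dihydroxyethyl]-6-methyl-1,2-dioxane | CC(C)(C)[Si](OC[C@@H](C)[C@@H]1CC[C@@](C)([C@H](O)CO)OO1)(c1ccccc1)c1ccccc1 | intermediate
19 | (3S,6S)-6-formyl-6-methyl-3-[(2R)-1-(TBDPSO)propan-2-yl]-1,2-dioxane | CC(C)(C)[Si](OC[C@@H](C)[C@@H]1CC[C@@](C)(C=O)OO1)(c1ccccc1)c1ccccc1 | intermediate
20 | (3S,6S)-6-ethenyl-6-methyl-3-[(2R)-1-(TBDPSO)propan-2-yl]-1,2-dioxane | CC(C)(C)[Si](OC[C@@H](C)[C@@H]1CC[C@@](C)(C=C)OO1)(c1ccccc1)c1ccccc1 | intermediate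
21 | dihydro-β-ionone, 4-(2,6,6-trimethylcyclohex-1-en-1-yl)butan-2-one | CC(=O)CCC1=C(C)CCCC1(C)C | starting material
22 | diethyl 4-(2,6,6-trimethylcyclohex-1-en-1-yl)but-1-en-2-yl phosphate (not isolated) | C=C(CCC1=C(C)CCCC1(C)C)OP(=O)(OCC)OCC | intermediate
23 | 2-(but-3-yn-1-yl)-1,3,3-trimethylcyclohex-1-ene | C#CCCC1=C(C)CCCC1(C)C | intermediate
24 | dimethyl[(1E)-2-methyl-4-(2,6,6-trimethylcyclohex-1-en-1-yl)but-1-en-1-yl]alane (not isolated) | C[Al](C)/C=C(\C)CCC1=C(C)CCCC1(C)C | intermediate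
25 | 2-[(3E)-4-iodo-3-methylbut-3-en-1-yl]-1,3,3-trimethylcyclohex-1-ene | I/C=C(\C)CCC1=C(C)CCCC1(C)C | intermediate
26 | 3-[(3E)-4-iodo-3-methylbut-3-en-1-yl]-2,4,4-trimethylcyclohex-2-en-1-one | I/C=C(\C)CCC1=C(C)C(=O)CCC1(C)C | intermediate
27 | (3S,6R)-6-[2-(9-borabicyclo[3.3.1]nonan-9-yl)ethyl]-6-methyl-3-[(2R)-1-(TBDPSO)propan-2-yl]-1,2-dioxane (not isolated) | CC(C)(C)[Si](OC[C@@H](C)[C@@H]1CC[C@@](C)(CCB2C3CCCC2CCC3)OO1)(c1ccccc1)c1ccccc1 | intermediate
28 | (3S,6R)-3-[(2R)-1-(TBDPSO)propan-2-yl]-6-methyl-6-[(3E)-4-methyl-6-(2,6,6-trimethyl-3-oxocyclohex-1-en-1-yl)hex-3-en-1-yl]-1,2-dioxane | CC(C)(C)[Si](OC[C@@H](C)[C@@H]1CC[C@@](C)(CC/C=C(\C)CCC2=C(C)C(=O)CCC2(C)C)OO1)(c1ccccc1)c1ccccc1 | intermediate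
29 | (2R)-2-[(3S,6R)-6-methyl-6-[(3E)-4-methyl-6-(2,6,6-trimethyl-3-oxocyclohex-1-en-1-yl)hex-3-en-1-yl]-1,2-dioxan-3-yl]propan-1-ol | OC[C@@H](C)[C@@H]1CC[C@@](C)(CC/C=C(\C)CCC2=C(C)C(=O)CCC2(C)C)OO1 | intermediate
30 | (2S)-2-[(3S,6R)-dioxanyl]propanal corresponding to 29 (not isolated) | O=C[C@@H](C)[C@@H]1CC[C@@](C)(CC/C=C(\C)CCC2=C(C)C(=O)CCC2(C)C)OO1 | intermediate
31 | (2S)-2-[(3S,6R)-6-methyl-6-[(3E)-4-methyl-6-(2,6,6-trimethyl-3-oxocyclohex-1-en-1-yl)hex-3-en-1-yl]-1,2-dioxan-3-yl]propanoic acid | OC(=O)[C@@H](C)[C@@H]1CC[C@@](C)(CC/C=C(\C)CCC2=C(C)C(=O)CCC2(C)C)OO1 | intermediate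
32 | methyl (2S)-2-[(3S,6R)-6-methyl-6-[(3E)-4-methyl-6-(2,6,6-trimethyl-3-oxocyclohex-1-en-1-yl)hex-3-en-1-yl]-1,2-dioxan-3-yl]propanoate | COC(=O)[C@@H](C)[C@@H]1CC[C@@](C)(CC/C=C(\C)CCC2=C(C)C(=O)CCC2(C)C)OO1 | target

Total step count: 21. Longest linear sequence: 17 (steps 1–7, 9–14, 18–21).

Steps most likely to fail

Step 9. Substitution at the beta-branched secondary carbon may be too slow. E2 loss of the sulfonate, attack of the peroxide anion at silicon and base-induced Kornblum–DeLaMare decay of the product would then gain ground.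
- The fallback sets out from mesylate 12 and comes back at dioxane 17. The two C–O bonds are made in the reverse order, so that the difficult substitution becomes intramolecular.
- Ethereal H2O2 with catalytic H3PMo12O40 perhydrolyses the epoxide of 12 at tertiary C6 with inversion. This gives the C6-hydroperoxy C7-hydroxy mesylate F1.
- One equivalent of KOtBu with 18-crown-6 in THF at 0 °C deprotonates only the hydroperoxide, which displaces the C3 mesylate in a 6-exo-tet SN2 closure with inversion.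
- Both centres undergo the same stereochemical events as in steps 9 and 11, so the product is 17 and steps 8 to 11 drop out.

Step 18. The O–O bond may be cleaved reductively by the borane or by zerovalent palladium and its ligands, or slow transmetallation may end in protodeboronation.
- The fallback sets out from aldehyde 19 and comes back at 28 without any borane.
- Ohira–Bestmann homologation (dimethyl 1-diazo-2-oxopropylphosphonate, K2CO3, MeOH) gives the C6-ethynyl dioxane F2.
- Sonogashira coupling with iodoalkene 26 (Pd(PPh3)2Cl2, CuI, Et3N, THF, rt) gives the conjugated enyne F3.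
- Diimide (2-nitrobenzenesulfonyl hydrazide, Et3N, or potassium azodicarboxylate, AcOH) then saturates the triple bond by way of the 1'Z,3'E-diene F4.
- Reduction is stopped at 28, because the alkyne and the disubstituted alkene accept diimide faster than the trisubstituted alkene and the tetrasubstituted enone.

Step 17. Site selectivity may be poor: oxidation may spread to the allylic positions of the iodoalkene, or the C–I bond may be lost oxidatively.
- The fallback sets out from alkyne 23 and comes back at 26. The oxidation is moved ahead of the carboalumination and the ketone is masked by a temporary reduction.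
- CrO3/3,5-dimethylpyrazole oxidises 23, which has no second alkene and no iodine, to the alkynyl enone F5.
- Luche reduction (NaBH4, CeCl3·7H2O, MeOH) gives the racemic alkynyl allylic alcohol F6.
- Carboalumination with one extra equivalent of Me3Al (Cp2ZrCl2, CH2Cl2) proceeds through the alkenylalane aluminium alkoxide F7, and iodinolysis gives the iodoalkenyl allylic alcohol F8.
- MnO2 in CH2Cl2 then restores the enone of 26 and erases the temporary carbinol centre.

Further compounds
F1 | step 9 | (2R,3R,6S,7R)-1-(TBDPSO)-8-(TBSO)-6-hydroperoxy-7-hydroxy-2,6-dimethyloctan-3-yl methanesulfonate | CC(C)(C)[Si](OC[C@@H](C)[C@H](OS(C)(=O)=O)CC[C@@](C)([C@H](O)CO[Si](C)(C)C(C)(C)C)OO)(c1ccccc1)c1ccccc1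
F2 | step 18 | (3S,6S)-6-ethynyl-6-methyl-3-[(2R)-1-(TBDPSO)propan-2-yl]-1,2-dioxane | CC(C)(C)[Si](OC[C@@H](C)[C@@H]1CC[C@@](C)(C#C)OO1)(c1ccccc1)c1ccccc1
F3 | step 18 | (3S,6S)-6-methyl-6-[(3E)-4-methyl-6-(2,6,6-trimethyl-3-oxocyclohex-1-en-1-yl)hex-3-en-1-yn-1-yl]-3-[(2R)-1-(TBDPSO)propan-2-yl]-1,2-dioxane | CC(C)(C)[Si](OC[C@@H](C)[C@@H]1CC[C@@](C)(C#C/C=C(\C)CCC2=C(C)C(=O)CCC2(C)C)OO1)(c1ccccc1)c1ccccc1
F4 | step 18 | (3S,6S)-6-methyl-6-[(1Z,3E)-4-methyl-6-(2,6,6-trimethyl-3-oxocyclohex-1-en-1-yl)hexa-1,3-dien-1-yl]-3-[(2R)-1-(TBDPSO)propan-2-yl]-1,2-dioxane | CC(C)(C)[Si](OC[C@@H](C)[C@@H]1CC[C@@](C)(/C=C\C=C(/C)CCC2=C(C)C(=O)CCC2(C)C)OO1)(c1ccccc1)c1ccccc1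
F5 | step 17 | 3-(but-3-yn-1-yl)-2,4,4-trimethylcyclohex-2-en-1-one | C#CCCC1=C(C)C(=O)CCC1(C)C
F6 | step 17 | 3-(but-3-yn-1-yl)-2,4,4-trimethylcyclohex-2-en-1-ol (racemic) | C#CCCC1=C(C)C(O)CCC1(C)C
F7 | step 17 | dimethylaluminium alkoxide of the (E)-alkenyl(dimethyl)alane derived from F6 | C[Al](C)/C=C(\C)CCC1=C(C)C(O[Al](C)C)CCC1(C)C
F8 | step 17 | 3-[(3E)-4-iodo-3-methylbut-3-en-1-yl]-2,4,4-trimethylcyclohex-2-en-1-ol (racemic) | I/C=C(\C)CCC1=C(C)C(O)CCC1(C)C
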